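The oxygenated ring A of chiricanine C bears oxygen on C3 and C5 with the prenylated C4 between them (stilbene numbering), the signature of an aromatised cyclohexane-1,3-dione; it is therefore cut at C1–C2 and C3–C4. Dimethyl malonate 1 and prenyl bromide 2 give prenylmalonate 3, while cinnamaldehyde 4 and ketone 5 give the open-chain E,E-dienone 6, whose homoprenyl tail is the future C4 prenyl group. In one operation 3 adds 1,4 to 6 and the keto diester 7 so formed closes by Claisen condensation to cyclohexanedione 8, carrying both prenyl groups, the styryl group and both oxygens. Ester removal, O-methylation and dehydrogenation then finish the synthesis.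

Key step: step 3

Remark: ring A of the target is numbered as in a stilbene (C1 styryl, C2 and C4 prenyl, C3 methoxy, C5 hydroxy, C6 hydrogen), and intermediates use their own IUPAC locants. The sp3 centres formed along the way are uncontrolled mixtures that all vanish on aromatisation; the only stereo-element of the target is the E double bond brought in with cinnamaldehyde.

Step 1
Reactants: 1 dimethyl malonate; 2 prenyl bromide (1-bromo-3-methylbut-2-ene)
Product: 3 dimethyl 2-(3-methylbut-2-enyl)propanedioate
Conditions: NaH (1.0 equiv), THF, 0 °C; then 2, 0 °C to rt (1 in 1.5-fold excess)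
Reagents that add atoms: none
Why: Malonic ester alkylation, an SN2 displacement at the primary allylic carbon of 2 by the sodium enolate of 1, with the excess of 1 suppressing dialkylation and no stereocentre formed.

Step 2
Reactants: 4 trans-cinnamaldehyde; 5 6-methylhept-5-en-2-one
Product: 6 (1E,3E)-9-methyl-1-phenyldeca-1,3,8-trien-5-one
Conditions: 10% aq. NaOH (cat.), EtOH, 0 °C to rt (5 in excess)
Reagents that add atoms: none
Why: Claisen–Schmidt crossed aldol condensation in which the non-enolisable aldehyde 4 is attacked by the ketone through its methyl group (under hydroxide only the methyl-side aldol dehydrates readily, the methylene-side aldol reverting), and E1cB dehydration gives the new double bond in the conjugated E form.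

Step 3
Reactants: 3 dimethyl 2-(3-methylbut-2-enyl)propanedioate; 6 (1E,3E)-9-methyl-1-phenyldeca-1,3,8-trien-5-one
Product: 8 methyl 1,3-bis(3-methylbut-2-enyl)-2,4-dioxo-6-[(E)-2-phenylethenyl]cyclohexane-1-carboxylate (diastereomer mixture), via open-chain Michael adduct 7 (not isolated)
Conditions: NaOMe (1.2 equiv), MeOH, reflux; then 1 M HCl, 0 °C
Reagents that add atoms: none
Why: Michael–Claisen annulation of an enone with a malonate, the established route to 5-substituted cyclohexane-1,3-diones: the sodium enolate of 3 adds to C3 of 6 (the enone β-carbon) to give keto diester 7, forming C1–C6 of 8 (C1–C2 of the target), proton transfer then places the enolate on the ketone's α′-methylene (C6 of 6), and this carbon attacks one ester carbonyl with loss of methoxide, forming C2–C3 of 8 (C3–C4 of the target). The ring closes in the 6-exo-trig mode, the enolate carbon attacking an ester C=O that lies outside the forming ring, and the closure is made irreversible by deprotonation of the new 1,3-dione at C3, the resulting vinylogous carboxylate resisting retro-Claisen cleavage. The sp3 centres C1 and C6 (and the labile C3) form without control as a diastereomer mixture, which is acceptable because all of them become sp2 on aromatisation. The selectivity the step needs is 1,4- over 1,6-addition: the δ-carbon of 6 carries the phenyl group, is the more hindered terminus and would lose its styrene conjugation on attack, conjugate addition is reversible under methoxide, and only the 1,4-adduct 7 can close a six-membered dione, so the equilibrium should drain toward 8. The α-methylene of 7 cannot compete in the closure since it would form a four-membered ring, and using methoxide with methyl esters removes ester exchange as a variable.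

Step 4
Reactants: 8 methyl 1,3-bis(3-methylbut-2-enyl)-2,4-dioxo-6-[(E)-2-phenylethenyl]cyclohexane-1-carboxylate
Product: 9 2,4-bis(3-methylbut-2-enyl)-5-[(E)-2-phenylethenyl]cyclohexane-1,3-dione (diastereomer mixture, largely enolised)
Conditions: LiCl, H2O, DMSO, 130 °C
Reagents that add atoms: none
Why: Krapcho dealkoxycarbonylation, in which chloride removes the ester methyl group by SN2 attack (so the hindered acyl carbon on the quaternary centre need not be attacked), the β-keto carboxylate loses CO2 and water protonates the enolate; the near-neutral medium avoids the acid-induced cyclisation of a prenyl group onto the enolised dione that a hot acidic decarboxylation would risk.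

Step 5
Reactants: 9 2,4-bis(3-methylbut-2-enyl)-5-[(E)-2-phenylethenyl]cyclohexane-1,3-dione
Product: 10 3-methoxy-2,4-bis(3-methylbut-2-enyl)-5-[(E)-2-phenylethenyl]cyclohex-2-en-1-one (diastereomer mixture)
Conditions: TMSCHN2 (hexanes), PhMe–MeOH, 0 °C to rt; chromatography
Reagents that add atoms: trimethylsilyldiazomethane, C[Si](C)(C)C=[N+]=[N-]
Why: O-Alkylation of an enolised cyclic 1,3-dione (a vinylogous acid) by diazomethane generated in situ, which methylates oxygen only and, being a small and very reactive electrophile, discriminates least against the more crowded oxygen on C3 of 9 (the carbonyl carbon between the prenyl-bearing C2 and C4), so that 10 should form beside material methylated on the C1 oxygen; 10 is isolated by chromatography and the remainder is returned to 9 by mild aqueous acid hydrolysis for another pass.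

Step 6
Reactants: 10 3-methoxy-2,4-bis(3-methylbut-2-enyl)-5-[(E)-2-phenylethenyl]cyclohex-2-en-1-one
Product: 14 chiricanine C (3-methoxy-2,4-bis(3-methylbut-2-enyl)-5-[(E)-2-phenylethenyl]phenol), via α-phenylselanyl ketone 11 (not isolated), via selenoxide 12 (not isolated), via cyclohexa-2,5-dienone tautomer 13 (not isolated)
Conditions: LiN(iPr)2 (1.1 equiv), THF, −78 °C; PhSeCl (1.05 equiv), −78 °C; then 30% H2O2, pyridine, CH2Cl2, 0 °C to rt
Reagents that add atoms: none
Why: α′-Selenenylation and selenoxide syn-elimination of a vinylogous ester, the standard dehydrogenation of 3-alkoxycyclohexenones to resorcinol monoethers: kinetic deprotonation occurs at the C6 methylene, selenium should enter trans to the C5 styryl group and hence cis to the C5 hydrogen it must remove, and the cross-conjugated dienone 13 tautomerises to the phenol under the drive of aromaticity, while the enolate outcompetes the prenyl double bonds for PhSeCl at −78 °C and pyridine-buffered H2O2 leaves the alkenes and the E-styryl bond alone.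

Compound list

1 | dimethyl malonate | COC(=O)CC(=O)OC | starting material
2 | prenyl bromide (1-bromo-3-methylbut-2-ene) | CC(C)=CCBr | starting material
3 | dimethyl 2-(3-methylbut-2-enyl)propanedioate | COC(=O)C(CC=C(C)C)C(=O)OC | intermediate
4 | trans-cinnamaldehyde ((E)-3-phenylprop-2-enal) | O=C/C=C/c1ccccc1 | starting material
5 | 6-methylhept-5-en-2-one | CC(=O)CCC=C(C)C | starting material
6 | (1E,3E)-9-methyl-1-phenyldeca-1,3,8-trien-5-one | O=C(CCC=C(C)C)/C=C/C=C/c1ccccc1 | intermediate
7 | dimethyl 2-(3-methylbut-2-enyl)-2-[(1E)-9-methyl-5-oxo-1-phenyldeca-1,8-dien-3-yl]propanedioate (racemic) | COC(=O)C(CC=C(C)C)(C(=O)OC)C(/C=C/c1ccccc1)CC(=O)CCC=C(C)C | intermediate (not isolated)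
8 | methyl 1,3-bis(3-methylbut-2-enyl)-2,4-dioxo-6-[(E)-2-phenylethenyl]cyclohexane-1-carboxylate (diastereomer mixture) | COC(=O)C1(CC=C(C)C)C(=O)C(CC=C(C)C)C(=O)CC1/C=C/c1ccccc1 | intermediate
9 | 2,4-bis(3-methylbut-2-enyl)-5-[(E)-2-phenylethenyl]cyclohexane-1,3-dione (diastereomer mixture) | O=C1CC(/C=C/c2ccccc2)C(CC=C(C)C)C(=O)C1CC=C(C)C | intermediate
10 | 3-methoxy-2,4-bis(3-methylbut-2-enyl)-5-[(E)-2-phenylethenyl]cyclohex-2-en-1-one (diastereomer mixture) | COC1=C(CC=C(C)C)C(=O)CC(/C=C/c2ccccc2)C1CC=C(C)C | intermediate
11 | 3-methoxy-2,4-bis(3-methylbut-2-enyl)-5-[(E)-2-phenylethenyl]-6-(phenylselanyl)cyclohex-2-en-1-one | COC1=C(CC=C(C)C)C(=O)C([Se]c2ccccc2)C(/C=C/c3ccccc3)C1CC=C(C)C | intermediate (not isolated)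
12 | 6-(benzeneseleninyl)-3-methoxy-2,4-bis(3-methylbut-2-enyl)-5-[(E)-2-phenylethenyl]cyclohex-2-en-1-one | COC1=C(CC=C(C)C)C(=O)C([Se](=O)c2ccccc2)C(/C=C/c3ccccc3)C1CC=C(C)C | intermediate (not isolated)
13 | 3-methoxy-2,4-bis(3-methylbut-2-enyl)-5-[(E)-2-phenylethenyl]cyclohexa-2,5-dien-1-one | COC1=C(CC=C(C)C)C(=O)C=C(/C=C/c2ccccc2)C1CC=C(C)C | intermediate (not isolated)
14 | chiricanine C, 3-methoxy-2,4-bis(3-methylbut-2-enyl)-5-[(E)-2-phenylethenyl]phenol | COc1c(CC=C(C)C)c(O)cc(/C=C/c2ccccc2)c1CC=C(C)C | target

Total step count: 6. Longest linear sequence: 5 steps (steps 2 to 6 from 4 and 5; equally steps 1 and 3 to 6 from 1 and 2).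

Steps most likely to fail

Step 3. The conjugate addition of the tertiary malonate anion is sterically demanding and reversible, so the equilibrium may stay on the side of the components. Base-induced self-condensation of the dienone, or attack at its phenyl-bearing terminus, may then consume material before the ring closes. The fallback sets out from 6 and builds the ring with the unhindered donor first. Unsubstituted dimethyl malonate 1 (NaOMe, MeOH, reflux) should add to 6 to give dimethyl 2-[(1E)-9-methyl-5-oxo-1-phenyldeca-1,8-dien-3-yl]propanedioate F1, which closes in the same flask to methyl 3-(3-methylbut-2-enyl)-2,4-dioxo-6-[(E)-2-phenylethenyl]cyclohexane-1-carboxylate F2. Double deprotonation of F2 (LiN(iPr)2, 2.2 equiv, THF, −78 to 0 °C) and alkylation with prenyl bromide 2 at the less stabilised ester-enolate carbon C1 installs the second prenyl group after ring formation. The fallback comes back to the route at 8.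

Step 5. Methyl transfer may go largely to the less crowded oxygen, so that little of the required enol ether is obtained even with recycling. The fallback sets out from 9 and aromatises before the two oxygens are told apart.
- Double deprotonation (LiN(iPr)2, 2.2 equiv, THF–DMPU, −78 °C) and PhSeCl should selenenylate the ring methylene to give 2,4-bis(3-methylbut-2-enyl)-5-[(E)-2-phenylethenyl]-6-(phenylselanyl)cyclohexane-1,3-dione F3.
- H2O2 and pyridine oxidise it to 6-(benzeneseleninyl)-2,4-bis(3-methylbut-2-enyl)-5-[(E)-2-phenylethenyl]cyclohexane-1,3-dione F4.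
- Syn-elimination gives 2,6-bis(3-methylbut-2-enyl)-5-[(E)-2-phenylethenyl]cyclohex-4-ene-1,3-dione F5, which enolises to 2,4-bis(3-methylbut-2-enyl)-5-[(E)-2-phenylethenyl]benzene-1,3-diol F6.
- iPr3SiCl and imidazole in DMF at 0 °C should silylate only the hydroxyl flanked by a single ring substituent, giving 2,6-bis(3-methylbut-2-enyl)-3-[(E)-2-phenylethenyl]-5-[tri(propan-2-yl)silyloxy]phenol F7.
- NaH and MeI in THF at 0 °C methylate the remaining, doubly flanked hydroxyl to give [3-methoxy-2,4-bis(3-methylbut-2-enyl)-5-[(E)-2-phenylethenyl]phenoxy]tri(propan-2-yl)silane F8.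
- Bu4NF in THF removes the silyl group.

The fallback comes back to the route at 14 and bypasses 10 to 13.

Step 6. Electrophilic selenium may add across the prenyl double bonds, and the selenenic acid released during the peroxide stage may attack the electron-rich product. Elimination also stalls if selenium enters cis to the styryl group, where no syn hydrogen is available. The fallback sets out from 10 and uses a Saegusa–Ito dehydrogenation. LiN(iPr)2 then Me3SiCl (THF, −78 °C) should give trimethyl{[4-methoxy-3,5-bis(3-methylbut-2-enyl)-6-[(E)-2-phenylethenyl]cyclohexa-1,3-dien-2-yl]oxy}silane F9. Pd(OAc)2 (divalent palladium, stoichiometric) in MeCN at rt palladates the former C6, and β-hydride elimination of the C5 hydrogen gives the dienone. The fallback comes back to the route at 13, which tautomerises to 14, and uses neither electrophilic selenium nor peroxide.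

Further compounds

F1 | step 3 | dimethyl 2-[(1E)-9-methyl-5-oxo-1-phenyldeca-1,8-dien-3-yl]propanedioate | COC(=O)C(C(=O)OC)C(/C=C/c1ccccc1)CC(=O)CCC=C(C)C
F2 | step 3 | methyl 3-(3-methylbut-2-enyl)-2,4-dioxo-6-[(E)-2-phenylethenyl]cyclohexane-1-carboxylate | COC(=O)C1C(=O)C(CC=C(C)C)C(=O)CC1/C=C/c1ccccc1
F3 | step 5 | 2,4-bis(3-methylbut-2-enyl)-5-[(E)-2-phenylethenyl]-6-(phenylselanyl)cyclohexane-1,3-dione | O=C1C([Se]c2ccccc2)C(/C=C/c3ccccc3)C(CC=C(C)C)C(=O)C1CC=C(C)C
F4 | step 5 | 6-(benzeneseleninyl)-2,4-bis(3-methylbut-2-enyl)-5-[(E)-2-phenylethenyl]cyclohexane-1,3-dione | O=C1C([Se](=O)c2ccccc2)C(/C=C/c3ccccc3)C(CC=C(C)C)C(=O)C1CC=C(C)C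
F5 | step 5 | 2,6-bis(3-methylbut-2-enyl)-5-[(E)-2-phenylethenyl]cyclohex-4-ene-1,3-dione | O=C1C=C(/C=C/c2ccccc2)C(CC=C(C)C)C(=O)C1CC=C(C)C
F6 | step 5 | 2,4-bis(3-methylbut-2-enyl)-5-[(E)-2-phenylethenyl]benzene-1,3-diol | Oc1cc(/C=C/c2ccccc2)c(CC=C(C)C)c(O)c1CC=C(C)C
F7 | step 5 | 2,6-bis(3-methylbut-2-enyl)-3-[(E)-2-phenylethenyl]-5-[tri(propan-2-yl)silyloxy]phenol | CC(C)[Si](Oc1cc(/C=C/c2ccccc2)c(CC=C(C)C)c(O)c1CC=C(C)C)(C(C)C)C(C)C
F8 | step 5 | [3-methoxy-2,4-bis(3-methylbut-2-enyl)-5-[(E)-2-phenylethenyl]phenoxy]tri(propan-2-yl)silane | COc1c(CC=C(C)C)c(O[Si](C(C)C)(C(C)C)C(C)C)cc(/C=C/c2ccccc2)c1CC=C(C)C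
F9 | step 6 | trimethyl{[4-methoxy-3,5-bis(3-methylbut-2-enyl)-6-[(E)-2-phenylethenyl]cyclohexa-1,3-dien-2-yl]oxy}silane | COC1=C(CC=C(C)C)C(O[Si](C)(C)C)=CC(/C=C/c2ccccc2)C1CC=C(C)C
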